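**Strategy.** Ring labels: C1 is the quaternary carbon (methyl, polyene chain), C2 the CH bearing hydroxypropyl, C3 the alkylidene carbon, C6 the carbinol carbon. The route rests on disconnecting C1–C2 by a ring-contracting Ireland–Claisen rearrangement. It exploits the γ,δ-unsaturated acid latent in C(methyl)–C1–C2–C3=C4 once the C3 alkylidene is redrawn as a ring diene. The precursor is a mevalonolactone-like δ-lactone, a 6-dienyl-4-hydroxy-4-methyl-3-vinyltetrahydropyran-2-one. One operation closes the carbocycle and sets C1 and C2 from the lactone's two stereocentres and its E-alkene. The lactone carbonyl becomes the C1 methyl, the vinyl group anchors a B-alkyl Suzuki union with the C14 side chain, and cis-1,4-hydrogenation fixes the enal geometry.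

Key step: step 14

Remark: the α-carbon of 30–32 (C3 of the lactone) is formed as a mixture of epimers; this has no consequence because it is trigonal in 33.
Remark: the catalyst antipodes in steps 1 and 11 are those that give the configurations drawn; the one named in step 1 is assumed by analogy with aryl aldehydes.

**Side chain (steps 1–5)**

Step 1
Reactants: 1 3-methylbut-2-enal; 2 allenylboronic acid pinacol ester
Product: 4 (R)-6-methylhept-5-en-1-yn-4-ol, via pinacol borate ester 3 (not isolated)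
Conditions: (R)-TRIP phosphoric acid (5 mol %), 4 Å MS, toluene, 0 °C; aq. NaHCO3
Reagents that add atoms: none
Why: Chiral-phosphoric-acid-catalysed asymmetric propargylation with the allenylboronate (closed six-membered transition state) should give the homopropargylic alcohol, the carbinol centre being set by the catalyst.

Step 2
Reactants: 4 (R)-6-methylhept-5-en-1-yn-4-ol
Product: 5 TBDPS ether of 4
Conditions: TBDPSCl, imidazole, DMF, 23 °C
Reagents that add atoms: tert-butylchlorodiphenylsilane, CC(C)(C)[Si](Cl)(c1ccccc1)c1ccccc1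
Why: Standard silylation of a secondary alcohol; TBDPS is chosen because it should survive the graded desilylation of step 20.

Step 3
Reactants: 5 TBDPS ether of 4
Product: 7 TBDPS ether of (1E,4R)-1-iodo-2,6-dimethylhepta-1,5-dien-4-ol, via alkenylalane 6 (not isolated)
Conditions: Me3Al, Cp2ZrCl2 (20 mol %), H2O (1 equiv), CH2Cl2, −30 → 0 °C; then I2, THF, −30 °C
Reagents that add atoms: trimethylaluminium, C[Al](C)C; iodine, II
Why: Zirconium-catalysed syn-carboalumination of the terminal alkyne places methyl and aluminium cis, and iodinolysis with retention should give the (E)-iodoalkene while the trisubstituted alkene stays inert.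

Step 4
Reactants: 7 TBDPS ether of (1E,4R)-1-iodo-2,6-dimethylhepta-1,5-dien-4-ol; 8 (4-bromobut-1-yn-1-yl)trimethylsilane
Product: 11 TBDPS ether of (4R,6E)-2,6-dimethylundeca-2,6-dien-10-yn-4-ol, via alkylzinc bromide 9 (not isolated), via silylated enyne 10 (not isolated)
Conditions: 8, Zn dust, LiCl, THF, 50 °C; then 7, Pd(PPh3)4 (5 mol %), THF, 23 °C; then K2CO3, MeOH, 23 °C
Reagents that add atoms: none
Why: Negishi sp3–sp2 cross-coupling proceeds with retention of the alkene geometry, and methanolysis then removes only the alkynyl TMS group.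

Step 5
Reactants: 11 TBDPS ether of (4R,6E)-2,6-dimethylundeca-2,6-dien-10-yn-4-ol
Product: 13 TBDPS ether of (1E,5E,8R)-1-iodo-2,6,10-trimethylundeca-1,5,9-trien-8-ol, via alkenylalane 12 (not isolated)
Conditions: Me3Al, Cp2ZrCl2 (20 mol %), H2O (1 equiv), CH2Cl2, −30 → 0 °C; then I2, THF, −30 °C
Reagents that add atoms: trimethylaluminium, C[Al](C)C; iodine, II
Why: A second zirconium-catalysed syn-carboalumination and iodinolysis should install the second (E)-trisubstituted alkene as the iodoalkene needed for the fragment union.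

**Core (steps 6–18)**

Step 6
Reactants: 14 pent-4-en-1-ol
Product: 15 tert-butyldimethyl(pent-4-en-1-yloxy)silane
Conditions: TBSCl, imidazole, DMF, 23 °C
Reagents that add atoms: tert-butylchlorodimethylsilane, CC(C)(C)[Si](C)(C)Cl
Why: Standard silylation of a primary alcohol.

Step 7
Reactants: 15 tert-butyldimethyl(pent-4-en-1-yloxy)silane; 16 (E)-but-2-enal
Product: 17 (E)-6-(tert-butyldimethylsilyloxy)hex-2-enal
Conditions: Hoveyda–Grubbs II (3 mol %), CH2Cl2, 40 °C
Reagents that add atoms: none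
Why: Olefin cross-metathesis of a terminal alkene with crotonaldehyde is E-selective under thermodynamic control and is driven by loss of propene.

Step 8
Reactants: 17 (E)-6-(tert-butyldimethylsilyloxy)hex-2-enal
Product: 19 (Z)-2-bromo-6-(tert-butyldimethylsilyloxy)hex-2-enal, via dibromide 18 (not isolated)
Conditions: Br2, CH2Cl2, −78 °C; then Et3N, −78 → 0 °C
Reagents that add atoms: bromine, BrBr
Why: Bromination followed by base-induced dehydrobromination should give the favoured (Z)-2-bromoenal, in which the chain is trans to the formyl group.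

Step 9
Reactants: 20 2-bromoprop-2-en-1-ol
Product: 21 (2-bromoallyloxy)(tert-butyl)dimethylsilane
Conditions: TBSCl, imidazole, CH2Cl2, 23 °C
Reagents that add atoms: tert-butylchlorodimethylsilane, CC(C)(C)[Si](C)(C)Cl
Why: Standard silylation of a primary allylic alcohol.

Step 10
Reactants: 21 (2-bromoallyloxy)(tert-butyl)dimethylsilane; 19 (Z)-2-bromo-6-(tert-butyldimethylsilyloxy)hex-2-enal
Product: 24 (E)-6-(tert-butyldimethylsilyloxy)-2-[3-(tert-butyldimethylsilyloxy)prop-1-en-2-yl]hex-2-enal, via alkenyllithium 22 (not isolated), via alkenylzinc chloride 23 (not isolated)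
Conditions: 21, t-BuLi (2.0 equiv), Et2O, −78 °C; ZnCl2, THF, −78 → 0 °C; then 19, Pd(PPh3)4 (5 mol %), THF, 23 °C
Reagents that add atoms: none
Why: Negishi coupling of the alkenylzinc with the α-bromoenal tolerates the aldehyde and retains the alkene geometry, so the chain stays trans to the formyl group.

Step 11
Reactants: 24 (E)-6-(tert-butyldimethylsilyloxy)-2-[3-(tert-butyldimethylsilyloxy)prop-1-en-2-yl]hex-2-enal; 25 2-methoxypropene
Product: 27 (4S,5E)-9-(tert-butyldimethylsilyloxy)-5-[3-(tert-butyldimethylsilyloxy)prop-1-en-2-yl]-4-hydroxynon-5-en-2-one, via enol ether adduct 26 (not isolated)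
Conditions: Ti(IV)–binaphthyl Schiff base/3,5-di-tert-butylsalicylate catalyst (5 mol %), 2,6-di-tert-butyl-4-methylpyridine, 25 as solvent, 0 °C; then 0.5 M HCl, Et2O, 0 °C
Reagents that add atoms: water, O
Why: Catalytic enantioselective acetone aldol (ene-type addition of 2-methoxypropene, then enol ether hydrolysis) on the non-enolisable enal should set the (S)-carbinol by catalyst-controlled Si-face addition.

Step 12
Reactants: 27 (4S,5E)-9-(tert-butyldimethylsilyloxy)-5-[3-(tert-butyldimethylsilyloxy)prop-1-en-2-yl]-4-hydroxynon-5-en-2-one; 28 (E)-4-bromobut-2-enoic acid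
Product: 30 (E)-4-bromobut-2-enoate ester of 27, via acid chloride 29 (not isolated)
Conditions: 28, (COCl)2, DMF (cat.), CH2Cl2, 0 → 23 °C; then 27, pyridine, CH2Cl2, −20 °C
Reagents that add atoms: none
Why: Acylation with the acid chloride under cold, weakly basic conditions should esterify the secondary alcohol without β-elimination of the β-acyloxy ketone.

Step 13
Reactants: 30 (E)-4-bromobut-2-enoate ester of 27
Product: 32 (4R,6S)-6-dienyl-4-hydroxy-4-methyl-3-vinyltetrahydro-2H-pyran-2-one, via samarium dienolate 31 (not isolated)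
Conditions: SmI2 (2.2 equiv), THF, −78 °C; aq. NH4Cl
Reagents that add atoms: none
Why: SmI2-promoted intramolecular (vinylogous) Reformatsky aldol, with α-attack enforced by six-membered ring formation, should pass through a Sm(III)-chelated bicyclic transition state with the new C–O bond axial and the dienyl group equatorial, so that the tertiary hydroxyl ends trans to the dienyl group by 1,3-induction from the carbinol centre.

Step 14
Reactants: 32 (4R,6S)-6-dienyl-4-hydroxy-4-methyl-3-vinyltetrahydro-2H-pyran-2-one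
Product: 35 (1S,2S,6R)-2-[3-(tert-butyldimethylsilyloxy)propyl]-3-[3-(tert-butyldimethylsilyloxy)prop-1-en-2-yl]-6-methyl-6-(triethylsilyloxy)-1-vinylcyclohex-3-ene-1-carboxylic acid, via bis-silyl ketene acetal 33 (not isolated), via triethylsilyl ester 34 (not isolated)
Conditions: LDA (2.5 equiv), THF–DMPU, −78 °C; TESCl (3 equiv), −78 → 23 °C; then toluene, 110 °C; aq. K2CO3, then pH 4
Reagents that add atoms: chlorotriethylsilane, CC[Si](Cl)(CC)CC
Why: O-silylation of the alkoxide–dienolate dianion of 32 gives the cyclic silyl ketene acetal 33, whose C=C(OSi)–O–C–C=C array undergoes a concerted suprafacial [3,3]-sigmatropic (Ireland–Claisen) shift that joins the lactone α-carbon to the alkene terminus as the ring C–O bond breaks, the closest known reaction type being the ring-contracting ester-enolate Claisen rearrangement of 6-alkenyl δ-lactone silyl ketene acetals to cyclohex-3-enecarboxylic acids. The six-membered carbocycle is closed across the 3,6-positions of the oxacycle through a boat-like, bicyclo[2.2.2]octene-shaped transition state, the only one the two-carbon tether allows, so the oxygen heterocycle is exchanged for a carbocycle of the same size. The quaternary carbon is controlled by the lactone framework: the carboxyl stays on the face that carried the ring oxygen and therefore ends cis to the silyloxy group that step 13 set trans to the dienyl group, with the vinyl group on the other face. The neighbouring CH stereocentre is controlled by the E geometry of the trisubstituted alkene, whose propyl chain (trans to the carbinol carbon) ends cis to the carboxyl while only H occupies the crowded inside position of the boat. The ketene acetal geometry is fixed by the ring, so the step needs only [3,3] selectivity over β-elimination of silanolate and over desilylation, which dianion formation before silylation and neutral thermolysis should secure; the carbinol stereocentre that relays the chirality is consumed.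

Step 15
Reactants: 35 cyclohexene carboxylic acid
Product: 36 [(1R,2S,6R)-2-[3-(tert-butyldimethylsilyloxy)propyl]-3-[3-(tert-butyldimethylsilyloxy)prop-1-en-2-yl]-6-methyl-6-(triethylsilyloxy)-1-vinylcyclohex-3-en-1-yl]methanol
Conditions: LiAlH4, THF, 0 → 60 °C; Rochelle salt
Reagents that add atoms: none
Why: Hydride reduction of the hindered carboxylic acid to the neopentyl primary alcohol leaves the silyl ethers, the diene and the vinyl group untouched.

Step 16
Reactants: 36 dienyl primary alcohol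
Product: 37 [(1R,2S,3Z,6R)-2-[3-(tert-butyldimethylsilyloxy)propyl]-3-[1-(tert-butyldimethylsilyloxy)propan-2-ylidene]-6-methyl-6-(triethylsilyloxy)-1-vinylcyclohexyl]methanol
Conditions: (η6-naphthalene)Cr(CO)3 (20 mol %), H2 (50 atm), THF, 45 °C
Reagents that add atoms: none
Why: Chromium-tricarbonyl-catalysed 1,4-hydrogenation adds H2 across the termini of the η4-s-cis diene only, so the new methyl should end cis to ring C4 and the CH2OTBS group cis to C2 (tetrasubstituted Z-alkene), while the isolated vinyl group is not reduced.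

Step 17
Reactants: 37 alkylidenecyclohexyl methanol
Product: 38 (1S,2S,3Z,6R)-2-[3-(tert-butyldimethylsilyloxy)propyl]-3-[1-(tert-butyldimethylsilyloxy)propan-2-ylidene]-6-methyl-6-(triethylsilyloxy)-1-vinylcyclohexane-1-carbaldehyde
Conditions: Dess–Martin periodinane, NaHCO3, CH2Cl2, 0 → 23 °C
Reagents that add atoms: none
Why: Dess–Martin oxidation of the neopentyl primary alcohol should give a non-enolisable aldehyde, and the silylated tertiary oxygen cannot trigger retro-aldol cleavage.

Step 18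
Reactants: 38 neopentyl aldehyde
Product: 40 (1R,2S,3Z,6R)-2-[3-(tert-butyldimethylsilyloxy)propyl]-3-[1-(tert-butyldimethylsilyloxy)propan-2-ylidene]-1,6-dimethyl-6-(triethylsilyloxy)-1-vinylcyclohexane, via N-silyl hydrazone 39 (not isolated)
Conditions: TBSNHNHTBS, Sc(OTf)3 (1 mol %), CH2Cl2, 23 °C; then KOt-Bu, t-BuOH, DMSO, 23 °C
Reagents that add atoms: none
Why: Low-temperature Wolff–Kishner reduction through the N-silyl hydrazone (anionic diimide fragmentation with loss of N2) should turn the hindered formyl group into the ring methyl without radical intermediates that could cause vinyl migration.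

**Fragment union and endgame (steps 19–22)**

Step 19
Reactants: 40 vinylcyclohexane; 13 TBDPS ether of (1E,5E,8R)-1-iodo-2,6,10-trimethylundeca-1,5,9-trien-8-ol
Product: 42 fully silylated coupling product, via B-alkyl-9-BBN 41 (not isolated)
Conditions: 9-BBN, THF, 0 → 40 °C; then 13, Pd(dppf)Cl2 (10 mol %), AsPh3, Cs2CO3, DMF/H2O, 23 °C
Reagents that add atoms: none
Why: Anti-Markovnikov hydroboration of the only monosubstituted alkene and B-alkyl Suzuki–Miyaura coupling with the (E)-iodoalkene, with retention of geometry, should complete the homofarnesyl chain.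

Step 20
Reactants: 42 fully silylated coupling product
Product: 43 triol mono-TBDPS ether
Conditions: HF·pyridine, pyridine, THF, 0 → 23 °C
Reagents that add atoms: none
Why: Fluoride-mediated desilylation graded by steric demand should cleave the two primary TBS ethers and the tertiary TES ether while the secondary TBDPS ether survives.

Step 21
Reactants: 43 triol mono-TBDPS ether
Product: 44 (Z)-enal mono-TBDPS ether
Conditions: activated MnO2, CH2Cl2, 23 °C
Reagents that add atoms: none
Why: MnO2 oxidation is selective for the allylic primary alcohol, because the saturated primary and tertiary alcohols are inert and the second allylic alcohol is still silylated.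

Step 22
Reactants: 44 (Z)-enal mono-TBDPS ether
Product: 45 target, (2Z)-2-[(2S,3R,4R)-4-hydroxy-2-(3-hydroxypropyl)-3-[(3E,7E,10R)-10-hydroxy-4,8,12-trimethyltrideca-3,7,11-trien-1-yl]-3,4-dimethylcyclohexylidene]propanal
Conditions: TBAF, AcOH, THF, 23 °C
Reagents that add atoms: none
Why: Acetic-acid-buffered fluoride desilylation should remove the TBDPS group without base-induced deconjugation or E/Z isomerisation of the enal.

**Compound list**

1 | 3-methylbut-2-enal | CC(C)=CC=O | starting material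
2 | allenylboronic acid pinacol ester | C=C=CB1OC(C)(C)C(C)(C)O1 | starting material
3 | pinacol borate ester of 4 | CC(C)=C[C@H](OB1OC(C)(C)C(C)(C)O1)CC#C | intermediate (not isolated)
4 | (R)-6-methylhept-5-en-1-yn-4-ol | CC(C)=C[C@H](O)CC#C | intermediate
5 | (R)-tert-butyl[(6-methylhept-5-en-1-yn-4-yl)oxy]diphenylsilane | CC(C)=C[C@H](O[Si](c1ccccc1)(c1ccccc1)C(C)(C)C)CC#C | intermediate
6 | dimethyl[(1E,4R)-4-(TBDPS-oxy)-2,6-dimethylhepta-1,5-dien-1-yl]alane | CC(C)=C[C@H](O[Si](c1ccccc1)(c1ccccc1)C(C)(C)C)C/C(C)=C/[Al](C)C | intermediate (not isolated)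
7 | tert-butyl{[(1E,4R)-1-iodo-2,6-dimethylhepta-1,5-dien-4-yl]oxy}diphenylsilane | CC(C)=C[C@H](O[Si](c1ccccc1)(c1ccccc1)C(C)(C)C)C/C(C)=C/I | intermediate
8 | (4-bromobut-1-yn-1-yl)trimethylsilane | C[Si](C)(C)C#CCCBr | starting material
9 | [4-(trimethylsilyl)but-3-yn-1-yl]zinc bromide | C[Si](C)(C)C#CCC[Zn]Br | intermediate (not isolated)
10 | tert-butyl{[(4R,6E)-2,6-dimethyl-11-(trimethylsilyl)undeca-2,6-dien-10-yn-4-yl]oxy}diphenylsilane | CC(C)=C[C@H](O[Si](c1ccccc1)(c1ccccc1)C(C)(C)C)C/C(C)=C/CCC#C[Si](C)(C)C | intermediate (not isolated)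
11 | tert-butyl{[(4R,6E)-2,6-dimethylundeca-2,6-dien-10-yn-4-yl]oxy}diphenylsilane | CC(C)=C[C@H](O[Si](c1ccccc1)(c1ccccc1)C(C)(C)C)C/C(C)=C/CCC#C | intermediate
12 | dimethyl[(1E,5E,8R)-8-(TBDPS-oxy)-2,6,10-trimethylundeca-1,5,9-trien-1-yl]alane | CC(C)=C[C@H](O[Si](c1ccccc1)(c1ccccc1)C(C)(C)C)C/C(C)=C/CC/C(C)=C/[Al](C)C | intermediate (not isolated)
13 | tert-butyl{[(1E,5E,8R)-1-iodo-2,6,10-trimethylundeca-1,5,9-trien-8-yl]oxy}diphenylsilane | CC(C)=C[C@H](O[Si](c1ccccc1)(c1ccccc1)C(C)(C)C)C/C(C)=C/CC/C(C)=C/I | intermediate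
14 | pent-4-en-1-ol | C=CCCCO | starting material
15 | tert-butyldimethyl(pent-4-en-1-yloxy)silane | C=CCCCO[Si](C)(C)C(C)(C)C | intermediate
16 | (E)-but-2-enal | C/C=C/C=O | starting material
17 | (E)-6-(tert-butyldimethylsilyloxy)hex-2-enal | O=C/C=C/CCCO[Si](C)(C)C(C)(C)C | intermediate
18 | 2,3-dibromo-6-(tert-butyldimethylsilyloxy)hexanal | O=CC(Br)C(Br)CCCO[Si](C)(C)C(C)(C)C | intermediate (not isolated)
19 | (Z)-2-bromo-6-(tert-butyldimethylsilyloxy)hex-2-enal | O=C/C(Br)=C/CCCO[Si](C)(C)C(C)(C)C | intermediate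
20 | 2-bromoprop-2-en-1-ol | C=C(Br)CO | starting material
21 | (2-bromoallyloxy)(tert-butyl)dimethylsilane | C=C(Br)CO[Si](C)(C)C(C)(C)C | intermediate
22 | [3-(tert-butyldimethylsilyloxy)prop-1-en-2-yl]lithium | [Li]C(=C)CO[Si](C)(C)C(C)(C)C | intermediate (not isolated)
23 | [3-(tert-butyldimethylsilyloxy)prop-1-en-2-yl]zinc chloride | Cl[Zn]C(=C)CO[Si](C)(C)C(C)(C)C | intermediate (not isolated)
24 | (E)-6-(tert-butyldimethylsilyloxy)-2-[3-(tert-butyldimethylsilyloxy)prop-1-en-2-yl]hex-2-enal | O=C/C(=C/CCCO[Si](C)(C)C(C)(C)C)C(=C)CO[Si](C)(C)C(C)(C)C | intermediate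
25 | 2-methoxypropene | COC(C)=C | starting material
26 | (4S,5E)-2-methoxy enol ether adduct of 24 (4-hydroxy-2-methoxynona-1,5-diene skeleton) | C=C(OC)C[C@H](O)/C(=C/CCCO[Si](C)(C)C(C)(C)C)C(=C)CO[Si](C)(C)C(C)(C)C | intermediate (not isolated)
27 | (4S,5E)-9-(tert-butyldimethylsilyloxy)-5-[3-(tert-butyldimethylsilyloxy)prop-1-en-2-yl]-4-hydroxynon-5-en-2-one | CC(=O)C[C@H](O)/C(=C/CCCO[Si](C)(C)C(C)(C)C)C(=C)CO[Si](C)(C)C(C)(C)C | intermediate
28 | (E)-4-bromobut-2-enoic acid | OC(=O)/C=C/CBr | starting material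
29 | (E)-4-bromobut-2-enoyl chloride | O=C(Cl)/C=C/CBr | intermediate (not isolated)
30 | (E)-4-bromobut-2-enoate of 27 (S carbinol centre retained) | CC(=O)C[C@H](OC(=O)/C=C/CBr)/C(=C/CCCO[Si](C)(C)C(C)(C)C)C(=C)CO[Si](C)(C)C(C)(C)C | intermediate
31 | samarium(III) dienolate of 30 | CC(=O)C[C@H](OC(O[Sm](I)I)=CC=C)/C(=C/CCCO[Si](C)(C)C(C)(C)C)C(=C)CO[Si](C)(C)C(C)(C)C | intermediate (not isolated)
32 | (4R,6S)-6-{(3E)-7-(TBSO)-2-[(TBSO)methyl]hepta-1,3-dien-3-yl}-4-hydroxy-4-methyl-3-vinyltetrahydro-2H-pyran-2-one (C3 epimers) | C=CC1C(=O)O[C@H](/C(=C/CCCO[Si](C)(C)C(C)(C)C)C(=C)CO[Si](C)(C)C(C)(C)C)C[C@@]1(C)O | intermediate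
33 | bis(triethylsilyl) ketene acetal of 32 (2,4-bis(triethylsilyloxy)-3-vinyl-5,6-dihydro-4H-pyran) | C=CC1=C(O[Si](CC)(CC)CC)O[C@H](/C(=C/CCCO[Si](C)(C)C(C)(C)C)C(=C)CO[Si](C)(C)C(C)(C)C)C[C@@]1(C)O[Si](CC)(CC)CC | intermediate (not isolated)
34 | triethylsilyl ester of 35 | C=C[C@]1(C(=O)O[Si](CC)(CC)CC)[C@@H](CCCO[Si](C)(C)C(C)(C)C)C(C(=C)CO[Si](C)(C)C(C)(C)C)=CC[C@@]1(C)O[Si](CC)(CC)CC | intermediate (not isolated)
35 | (1S,2S,6R)-2-[3-(TBSO)propyl]-3-[3-(TBSO)prop-1-en-2-yl]-6-methyl-6-(triethylsilyloxy)-1-vinylcyclohex-3-ene-1-carboxylic acid | C=C[C@]1(C(=O)O)[C@@H](CCCO[Si](C)(C)C(C)(C)C)C(C(=C)CO[Si](C)(C)C(C)(C)C)=CC[C@@]1(C)O[Si](CC)(CC)CC | intermediate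
36 | [(1R,2S,6R)-2-[3-(TBSO)propyl]-3-[3-(TBSO)prop-1-en-2-yl]-6-methyl-6-(triethylsilyloxy)-1-vinylcyclohex-3-en-1-yl]methanol | C=C[C@]1(CO)[C@@H](CCCO[Si](C)(C)C(C)(C)C)C(C(=C)CO[Si](C)(C)C(C)(C)C)=CC[C@@]1(C)O[Si](CC)(CC)CC | intermediate
37 | [(1R,2S,3Z,6R)-2-[3-(TBSO)propyl]-3-[1-(TBSO)propan-2-ylidene]-6-methyl-6-(triethylsilyloxy)-1-vinylcyclohexyl]methanol | C=C[C@]1(CO)[C@@H](CCCO[Si](C)(C)C(C)(C)C)/C(=C(/C)CO[Si](C)(C)C(C)(C)C)CC[C@@]1(C)O[Si](CC)(CC)CC | intermediate
38 | (1S,2S,3Z,6R)-2-[3-(TBSO)propyl]-3-[1-(TBSO)propan-2-ylidene]-6-methyl-6-(triethylsilyloxy)-1-vinylcyclohexane-1-carbaldehyde | C=C[C@]1(C=O)[C@@H](CCCO[Si](C)(C)C(C)(C)C)/C(=C(/C)CO[Si](C)(C)C(C)(C)C)CC[C@@]1(C)O[Si](CC)(CC)CC | intermediate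
39 | N-(tert-butyldimethylsilyl)hydrazone of 38 | C=C[C@]1(C=NN[Si](C)(C)C(C)(C)C)[C@@H](CCCO[Si](C)(C)C(C)(C)C)/C(=C(/C)CO[Si](C)(C)C(C)(C)C)CC[C@@]1(C)O[Si](CC)(CC)CC | intermediate (not isolated)
40 | (1R,2S,3Z,6R)-2-[3-(TBSO)propyl]-3-[1-(TBSO)propan-2-ylidene]-1,6-dimethyl-6-(triethylsilyloxy)-1-vinylcyclohexane | C=C[C@]1(C)[C@@H](CCCO[Si](C)(C)C(C)(C)C)/C(=C(/C)CO[Si](C)(C)C(C)(C)C)CC[C@@]1(C)O[Si](CC)(CC)CC | intermediate
41 | B-alkyl-9-BBN from hydroboration of the vinyl group of 40 | B1(CC[C@]2(C)[C@@H](CCCO[Si](C)(C)C(C)(C)C)/C(=C(/C)CO[Si](C)(C)C(C)(C)C)CC[C@@]2(C)O[Si](CC)(CC)CC)C3CCCC1CCC3 | intermediate (not isolated)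
42 | fully silylated target (chain O-TBDPS, propyl O-TBS, allylic O-TBS, tertiary O-TES) | CC(C)=C[C@H](O[Si](c2ccccc2)(c3ccccc3)C(C)(C)C)C/C(C)=C/CC/C(C)=C/CC[C@]1(C)[C@@H](CCCO[Si](C)(C)C(C)(C)C)/C(=C(/C)CO[Si](C)(C)C(C)(C)C)CC[C@@]1(C)O[Si](CC)(CC)CC | intermediate
43 | triol (primary allylic, primary and tertiary OH free) with chain O-TBDPS | CC(C)=C[C@H](O[Si](c2ccccc2)(c3ccccc3)C(C)(C)C)C/C(C)=C/CC/C(C)=C/CC[C@]1(C)[C@@H](CCCO)/C(=C(/C)CO)CC[C@@]1(C)O | intermediate
44 | (Z)-enal with chain O-TBDPS | CC(C)=C[C@H](O[Si](c2ccccc2)(c3ccccc3)C(C)(C)C)C/C(C)=C/CC/C(C)=C/CC[C@]1(C)[C@@H](CCCO)/C(=C(/C)C=O)CC[C@@]1(C)O | intermediate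
45 | (2Z)-2-[(2S,3R,4R)-4-hydroxy-2-(3-hydroxypropyl)-3-[(3E,7E,10R)-10-hydroxy-4,8,12-trimethyltrideca-3,7,11-trien-1-yl]-3,4-dimethylcyclohexylidene]propanal | CC(C)=C[C@H](O)C/C(C)=C/CC/C(C)=C/CC[C@]1(C)[C@@H](CCCO)/C(=C(/C)C=O)CC[C@@]1(C)O | target

**Totals.** 22 steps in all; longest linear sequence 16 steps (6–8 and 10–22, from pent-4-en-1-ol).

**Steps most likely to fail**

Step 14. The boat-shaped [3,3] shift may be too slow, so that β-elimination of silanolate from the enolate, or thermal loss of the silyl groups from the ketene acetal, wins. The fallback sets out from 32 and returns at 36. The tertiary alcohol of 32 is silylated (TESOTf, 2,6-lutidine) to the triethylsilyl ether F1, DIBAL-H at −78 °C gives the lactol F2, and MsCl/Et3N dehydrates it to the cyclic enol ether, the 2-dienyl-4-methyl-4-(triethylsilyloxy)-5-vinyl-3,4-dihydro-2H-pyran F3. Triisobutylaluminium in CH2Cl2 (−78 → 0 °C) should then promote a Lewis-acid (ion-pair) Claisen ring contraction at the aldehyde oxidation level and reduce the aldehyde in the same flask, which gives alcohol 36 directly.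

Step 16. The hindered 2,3-disubstituted diene may fail to form the η4-s-cis chromium complex, so that the diene is returned or isomerised instead of reduced. The fallback sets out from 36 and returns at 37. Ni(cod)2/PCy3-catalysed 1,4-hydroboration with pinacolborane, which is Z-selective and places boron on the unsubstituted terminus, gives the allylboronate F4. NaOH/H2O2 gives the allylic alcohol F5, with the new CH2OH cis to ring C4. Corey–Kim chlorination (NCS, Me2S), selective for the allylic over the neopentyl alcohol, gives the allylic chloride F6, and LiEt3BH displaces chloride by SN2 to deliver 37.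

Step 13. The dienolate may be protonated or couple intermolecularly before it cyclises, or the 1,3-induction may be eroded. The fallback sets out from 27 and returns at 35. Alcohol 27 is acylated with bromoacetyl bromide/pyridine to the bromoacetate F7, and SmI2 at −78 °C (the standard α-bromo ester case) gives the α-unsubstituted hydroxy lactone F8. Its dianion (LDA, 2.2 equiv) adds to acetaldehyde to give the aldol F9, and MsCl with excess Et3N gives the α-ethylidene lactone F10. Under the conditions of step 14, γ-deprotonation of F10 gives the same dienolate, hence ketene acetal 33 and acid 35.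

Further compounds
F1 | step 14 | triethylsilyl ether of lactone 32 | C=CC1C(=O)O[C@H](/C(=C/CCCO[Si](C)(C)C(C)(C)C)C(=C)CO[Si](C)(C)C(C)(C)C)C[C@@]1(C)O[Si](CC)(CC)CC
F2 | step 14 | lactol from DIBAL-H reduction of F1 | C=CC1C(O)O[C@H](/C(=C/CCCO[Si](C)(C)C(C)(C)C)C(=C)CO[Si](C)(C)C(C)(C)C)C[C@@]1(C)O[Si](CC)(CC)CC
F3 | step 14 | (2S,4R)-2-dienyl-4-methyl-4-(triethylsilyloxy)-5-vinyl-3,4-dihydro-2H-pyran | C=CC1=CO[C@H](/C(=C/CCCO[Si](C)(C)C(C)(C)C)C(=C)CO[Si](C)(C)C(C)(C)C)C[C@@]1(C)O[Si](CC)(CC)CC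
F4 | step 16 | allylboronate from 1,4-hydroboration of 36 (CH2Bpin cis to ring C4) | C=C[C@]1(CO)[C@@H](CCCO[Si](C)(C)C(C)(C)C)/C(=C(/CB2OC(C)(C)C(C)(C)O2)CO[Si](C)(C)C(C)(C)C)CC[C@@]1(C)O[Si](CC)(CC)CC
F5 | step 16 | allylic alcohol from oxidation of F4 (new CH2OH cis to ring C4) | C=C[C@]1(CO)[C@@H](CCCO[Si](C)(C)C(C)(C)C)/C(=C(/CO)CO[Si](C)(C)C(C)(C)C)CC[C@@]1(C)O[Si](CC)(CC)CC
F6 | step 16 | allylic chloride from F5 | C=C[C@]1(CO)[C@@H](CCCO[Si](C)(C)C(C)(C)C)/C(=C(/CCl)CO[Si](C)(C)C(C)(C)C)CC[C@@]1(C)O[Si](CC)(CC)CC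
F7 | step 13 | bromoacetate ester of 27 | CC(=O)C[C@H](OC(=O)CBr)/C(=C/CCCO[Si](C)(C)C(C)(C)C)C(=C)CO[Si](C)(C)C(C)(C)C
F8 | step 13 | (4R,6S)-6-dienyl-4-hydroxy-4-methyltetrahydro-2H-pyran-2-one | C1C(=O)O[C@H](/C(=C/CCCO[Si](C)(C)C(C)(C)C)C(=C)CO[Si](C)(C)C(C)(C)C)C[C@@]1(C)O
F9 | step 13 | 3-(1-hydroxyethyl) aldol adduct of F8 | CC(O)C1C(=O)O[C@H](/C(=C/CCCO[Si](C)(C)C(C)(C)C)C(=C)CO[Si](C)(C)C(C)(C)C)C[C@@]1(C)O
F10 | step 13 | 3-ethylidene lactone from F9 | CC=C1C(=O)O[C@H](/C(=C/CCCO[Si](C)(C)C(C)(C)C)C(=C)CO[Si](C)(C)C(C)(C)C)C[C@@]1(C)O
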